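The readings come from a simulation with made-up constants, noise included.

Birch, run earlier with 0.75 M of substrate, and cedar, followed so far with 1.5 M, both sent their substrate down two roads, so I followed one molecule to its fork: it takes up dissolved gas and becomes target, or turns by itself into side product.

| setting | cedar | birch | flask |
|---|---|---|---|
| substrate | 1.5 M (in portions, 3) | 0.75 M (in portions, 3) | 1.5 M (in portions, 3) |
| gas phase | 200 mM (held) | 200 mM (held) | 200 mM (held) |
| remark | the very flask that is asked about, followed so far; portions every 10 s | run made earlier; portions every 10 s | the portions of substrate follow each other after 10 s, the first at the start |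
| time |  |  | 20 min |

| run | time / min | substrate / % | target / % | side product / % |
|---|---|---|---|---|
| cedar | 0.833 | 65.6 | 8.3 | 26.5 |
| cedar | 2.00 | 28.8 | 20.1 | 52.2 |
| cedar | 4.00 | 6.8 | 27.3 | 65.7 |
| cedar | 10.0 | 0.1 | 29.3 | 71.4 |
| birch | 2.50 | 18.4 | 25.0 | 55.2 |
| birch | 8.00 | 0 | 30.8 | 68.0 |
| birch | 12.0 | 0 | 30.6 | 68.2 |
| birch | 20.0 | 0.7 | 31.6 | 69.2 |

(readings scatter by 0.5 percentage points)

- what is said of target includes crystals
- crystals is a solid; its amount is given per volume of the solution
- at the start none of the gas is dissolved
- steps under discussion: gas phase <-> dissolved gas; substrate + dissolved gas -> target; substrate -> side product; 2 dissolved gas -> homo dimer; crystals <-> target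
- the reaction counts as stopped when no species that holds the substrate changes by six tenths of a point or more over the second half of the time

1. why nothing more happens at 20 min, or that something still does (all of the substrate has reacted / forward and back rates have come level / it is still moving)
2. part of the substrate gone at 20 min
3. the target standing at 20 min, as a percentage of the substrate charged
4. the side product standing at 20 min, as a percentage of the substrate charged

At cedar's 10.0 min reading, 29.1% of the reacted substrate had become target: this is the fork share, target over target plus side product, the chance that one reacted molecule took up dissolved gas.

I turned the settings by hand, one after the other. Time: with crystals counted as target, the steps under discussion consume neither product, so I expected the fork share to move while substrate remained to react, and cedar held 0.1% at that reading. Birch bore this out, with 31.2% at 8.00 min and 31.3% at 20.0 min. Portions: cedar's charge was in by 0.333 min, shorter than the half-life of 0.960 min I read from its substrate, so by hand cedar came close to a single charge. Charge: substrate cancels from the odds at the fork, which follow dissolved gas, so a larger charge acts through the gas it draws down. Birch's share stood above cedar's. Cedar, which began with none of the gas dissolved, had a share at 0.833 min of 23.9%, below its later one. Saturation: both runs held 200 mM, so the readings showed no effect of changing it.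

My reckoning for cedar at 20 min was full conversion, target 29.1% and side product 70.9%. The forecast said all of the substrate has reacted, conversion 100%, target 29.3% and side product 70.7%, on the ground that “Products then freeze, since the steps shown consume neither once substrate is gone”.

The outcome for cedar was: all of the substrate has reacted, with conversion >99.9%, target 29.4% and side product 70.6%, a fork share of 29.4%.

gas phase ⇌ dissolved gas, rate k1*(csat - [dissolved gas]) (kL = 0.0568 s⁻¹); substrate + dissolved gas → target (k = 0.0252 M⁻¹ s⁻¹); substrate → side product (k = 0.00820 s⁻¹); 2 dissolved gas → homo dimer (k = 0.0150 M⁻¹ s⁻¹); crystals ⇌ target, rate k5*(cs5 - [target]) while solid is left; crystals form when [target] > cs5 (solubility = 1.00 M, k = 0.248 s⁻¹) Over cedar's second half of the time no share moved more than 0.065 percentage points, while homo dimer, which holds no substrate, rose from 0.256 M to 0.555 M. Cedar's dissolved gas stood at 0.113 M at 0.333 min, below the held 200 mM, and the same flask without the transfer resistance gave 62.0% side product instead of 70.6%. The neighbour flask with 0.60 M of substrate had a fork share of 31.8%.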